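**Retrosynthetic overview**

1. The two propanoates go on last. Before that, the C–C bond between the alkene CH and the CH(CH3) carbon on the central pyranone (ring A) is cut: a nickel-catalysed enantioconvergent reductive coupling of a racemic pyranonyl-ethyl chloride (west half, ring A, acetate in place) with an (E)-alkenyl bromide (east half, ring B) joins the halves and sets that stereocentre.
2. The east half comes from a vinylogous aldol addition of the lateral lithium dienolate of 2,6-diethyl-3,5-dimethyl-4-pyranone to an α-methyl-β-silyloxy aldehyde (two stereocentres). The aldehyde comes from an Evans magnesium-catalysed anti-aldol on (E)-3-bromo-2-methylacrolein (two stereocentres).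
3. The west half comes from the same pyranone by two lateral C–H chlorinations, a nickel-catalysed asymmetric reductive acylation and a Felkin–Anh reduction (two stereocentres).
4. Ring order: ring A and ring B are one and the same compound, formed once in step 1 from pentan-3-one and propanoic anhydride. No ring is formed afterwards, so there is no propionate-aldol chain assembly and no triketone cyclisation on a chiral chain.

Assumption: the absolute sense of induction in the two nickel/bis(oxazoline) steps (3 and 13) is assigned by analogy with 1-arylethyl chlorides; if it proves opposite, the commercially available antipodal ligand is used and nothing else changes.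

**Route**

Step 1
Reactants: 1 pentan-3-one; 2 propanoic anhydride
Product: 4 2,6-diethyl-3,5-dimethyl-4H-pyran-4-one, via triketone 3 (not isolated)
Conditions: (EtCO)2O (2.2 equiv), polyphosphoric acid, 100 °C, 6 h; aq. Na2CO3 work-up, distillation
Reagents that add atoms: none
Why: Polyphosphoric-acid pyranone condensation, in which double C-acylation of the ketone at both α-carbons gives the 1,3,5-triketone that cyclodehydrates in the same pot to the symmetrical 4-pyranone, and no stereocentre is formed.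

Step 2
Reactants: 4 2,6-diethyl-3,5-dimethyl-4H-pyran-4-one
Product: 6 2-(1-chloroethyl)-6-ethyl-3,5-dimethyl-4H-pyran-4-one (racemic), via sodium dienolate 5 (not isolated)
Conditions: NaN(SiMe3)2 (1.05 equiv), THF, −78 °C, 45 min; cannulated into C2Cl6 (1.5 equiv), THF, −78 °C
Reagents that add atoms: hexachloroethane, ClC(Cl)(Cl)C(Cl)(Cl)Cl
Why: Lateral metalation followed by electrophilic enolate chlorination, because the ethyl CH2 is the vinylogous α-position of the pyranone and the ionic sodium dienolate is halogenated quickly at the exocyclic carbon by hexachloroethane with re-aromatisation, the new stereocentre being left racemic on purpose.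

Step 3
Reactants: 6 2-(1-chloroethyl)-6-ethyl-3,5-dimethyl-4H-pyran-4-one (racemic); 7 propanoyl chloride
Product: 8 2-ethyl-3,5-dimethyl-6-[(2R)-3-oxopentan-2-yl]-4H-pyran-4-one
Conditions: 7 (1.2 equiv), NiCl2·DME (10 mol %), 2,2′-(propane-2,2-diyl)bis[(4R)-4-phenyl-4,5-dihydrooxazole] (22 mol %), Mn powder (3 equiv), 2,6-dimethylbenzoic acid (0.75 equiv), DMA/THF 3:7, 20 °C, 24 h
Reagents that add atoms: none
Why: Proposed new method: the pyranonyl-ethyl chloride should behave as a secondary benzylic chloride in a nickel-catalysed asymmetric reductive acyl cross-electrophile coupling (closest known type: nickel/bis(oxazoline)/manganese coupling of 1-arylethyl chlorides with acid chlorides), since chlorine abstraction gives a planar radical stabilised by the pyranone π-system that is captured by the chiral acyl–nickel species, so both enantiomers of 6 converge on the (R)-ketone under base-free, slightly acidic conditions that do not epimerise the new C–H centre.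

Step 4
Reactants: 8 2-ethyl-3,5-dimethyl-6-[(2R)-3-oxopentan-2-yl]-4H-pyran-4-one
Product: 9 2-ethyl-6-[(2S,3S)-3-hydroxypentan-2-yl]-3,5-dimethyl-4H-pyran-4-one
Conditions: KBH(s-Bu)3 (1.2 equiv), THF, −78 °C, 1 h; AcOH quench at −78 °C
Reagents that add atoms: none
Why: Felkin–Anh-controlled hydride reduction, in which the bulky non-chelating hydride attacks the ketone anti to the pyranone ring (the large sp2 substituent) and past the small hydrogen to give the 2,3-anti alcohol with (S) configuration at the carbinol, while this nucleophilic reagent leaves the electron-rich pyranone carbonyl untouched.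

Step 5
Reactants: 9 2-ethyl-6-[(2S,3S)-3-hydroxypentan-2-yl]-3,5-dimethyl-4H-pyran-4-one
Product: 11 2-(1-chloroethyl)-6-[(2S,3S)-3-hydroxypentan-2-yl]-3,5-dimethyl-4H-pyran-4-one (both epimers at the CHCl carbon), via dilithium alkoxide dienolate 10 (not isolated)
Conditions: LiN(SiMe3)2 (2.2 equiv), THF, −78 °C, 1 h; C2Cl6 (1.3 equiv), −78 °C; AcOH quench at −78 °C
Reagents that add atoms: hexachloroethane, ClC(Cl)(Cl)C(Cl)(Cl)Cl
Why: Lateral metalation and enolate chlorination as in step 2, where the first equivalent of base makes the alkoxide (which blocks E1cB loss and disfavours deprotonation of the neighbouring tertiary C–H) and the second removes a proton from the unhindered CH2 of the remaining ethyl group, the C–Cl centre being formed as a mixture because the later coupling is stereoconvergent.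

Step 6
Reactants: 11 2-(1-chloroethyl)-6-[(2S,3S)-3-hydroxypentan-2-yl]-3,5-dimethyl-4H-pyran-4-one
Product: 12 (2S,3S)-2-[6-(1-chloroethyl)-3,5-dimethyl-4-oxo-4H-pyran-2-yl]pentan-3-yl acetate (both epimers at the CHCl carbon)
Conditions: Ac2O (2 equiv), pyridine (3 equiv), DMAP (5 mol %), CH2Cl2, 0 °C
Reagents that add atoms: acetic anhydride, CC(=O)OC(C)=O
Why: DMAP-catalysed esterification of the only hydroxyl present installs the acetate before the two hydroxyls that will carry propanoates exist, and the weak base at 0 °C neither displaces the chloride nor touches a stereocentre.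

Step 7
Reactants: 13 2-methylprop-2-enal (methacrolein)
Product: 15 (2E)-3-bromo-2-methylprop-2-enal, via dibromide 14 (not isolated)
Conditions: Br2 (1.0 equiv), CH2Cl2, −78 → 0 °C; then Et3N (1.2 equiv), 0 °C → rt
Reagents that add atoms: bromine, BrBr
Why: Bromination–dehydrobromination, in which bromine adds across the alkene and triethylamine removes HBr by E2 (the only acidified hydrogens are on CH2Br) to give the conjugated bromoenal as the E isomer with Br trans to CHO.

Step 8
Reactants: 15 (2E)-3-bromo-2-methylprop-2-enal; 16 (4R)-4-benzyl-3-propanoyl-1,3-oxazolidin-2-one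
Product: 18 (4R)-4-benzyl-3-[(2S,3R,4E)-5-bromo-3-hydroxy-2,4-dimethylpent-4-enoyl]-1,3-oxazolidin-2-one, via trimethylsilyl ether 17 (not isolated)
Conditions: 15 (1.2 equiv), MgCl2 (20 mol %), Et3N (2 equiv), Me3SiCl (1.5 equiv), EtOAc, 23 °C, 24 h; then MeOH, CF3CO2H (cat.), rt
Reagents that add atoms: none
Why: Evans magnesium-halide-catalysed anti-aldol, in which the chelated (Z)-magnesium enolate of the (R)-imide adds to the non-enolisable enal on the face opposite the benzyl group through a boat transition state to give the 2,3-anti adduct with (2S,3R) configuration, silyl trapping of the aldolate turning the catalyst over.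

Step 9
Reactants: 18 (4R)-4-benzyl-3-[(2S,3R,4E)-5-bromo-3-hydroxy-2,4-dimethylpent-4-enoyl]-1,3-oxazolidin-2-one
Product: 19 (4R)-4-benzyl-3-[(2S,3R,4E)-5-bromo-2,4-dimethyl-3-(triethylsilyloxy)pent-4-enoyl]-1,3-oxazolidin-2-one
Conditions: Et3SiOTf (1.3 equiv), 2,6-lutidine (2 equiv), CH2Cl2, −78 °C
Reagents that add atoms: triethylsilyl trifluoromethanesulfonate, CC[Si](CC)(CC)OS(=O)(=O)C(F)(F)F
Why: Silylation with the reactive silyl triflate protects the hindered allylic hydroxyl as a triethylsilyl ether that survives the hydride, enolate and nickel steps and is removed by fluoride at the end.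

Step 10
Reactants: 19 (4R)-4-benzyl-3-[(2S,3R,4E)-5-bromo-2,4-dimethyl-3-(triethylsilyloxy)pent-4-enoyl]-1,3-oxazolidin-2-one
Product: 20 (2R,3R,4E)-5-bromo-2,4-dimethyl-3-(triethylsilyloxy)pent-4-en-1-ol
Conditions: LiBH4 (1.5 equiv), H2O (1.1 equiv), Et2O, 0 °C; H2O quench
Reagents that add atoms: none
Why: Reductive cleavage of the N-acyl oxazolidinone with LiBH4 gives the primary alcohol and returns the auxiliary without enolising the α-centre, the alkenyl bromide and silyl ether being inert.

Step 11
Reactants: 20 (2R,3R,4E)-5-bromo-2,4-dimethyl-3-(triethylsilyloxy)pent-4-en-1-ol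
Product: 21 (2S,3R,4E)-5-bromo-2,4-dimethyl-3-(triethylsilyloxy)pent-4-enal
Conditions: Dess–Martin periodinane (1.3 equiv), pyridine (3 equiv), CH2Cl2, 0 °C → rt; used at once
Reagents that add atoms: none
Why: Dess–Martin oxidation under buffered non-basic conditions gives the α-methyl aldehyde without epimerisation.

Step 12
Reactants: 4 2,6-diethyl-3,5-dimethyl-4H-pyran-4-one; 21 (2S,3R,4E)-5-bromo-2,4-dimethyl-3-(triethylsilyloxy)pent-4-enal
Product: 23 2-[(2R,3R,4R,5R,6E)-7-bromo-3-hydroxy-4,6-dimethyl-5-(triethylsilyloxy)hept-6-en-2-yl]-6-ethyl-3,5-dimethyl-4H-pyran-4-one, via lithium dienolate 22 (not isolated)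
Conditions: 4 (2.0 equiv), LiN(SiMe3)2 (1.9 equiv), THF, −78 °C, 45 min; then 21 (1.0 equiv), −78 °C, 1 h; AcOH quench at −78 °C
Reagents that add atoms: none
Why: Vinylogous aldol addition of the lateral lithium dienolate, in which the exocyclic carbon attacks the aldehyde with Felkin–Anh control by the α-methyl group reinforced by 1,3-anti induction from the β-silyloxy group (2,3-anti aldehyde, matched case) to set C-3 of the heptenyl chain (R, 3,4-syn and 3,5-anti), while the open antiperiplanar transition state that keeps the aldehyde chain away from the ring C-3 methyl gives the 2,3-anti relationship that sets C-2 (R).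

Step 13
Reactants: 12 (2S,3S)-2-[6-(1-chloroethyl)-3,5-dimethyl-4-oxo-4H-pyran-2-yl]pentan-3-yl acetate; 23 2-[(2R,3R,4R,5R,6E)-7-bromo-3-hydroxy-4,6-dimethyl-5-(triethylsilyloxy)hept-6-en-2-yl]-6-ethyl-3,5-dimethyl-4H-pyran-4-one
Product: 24 (2S,3S)-2-{6-[(2S,3E,5R,6R,7R,8R)-8-(6-ethyl-3,5-dimethyl-4-oxo-4H-pyran-2-yl)-7-hydroxy-4,6-dimethyl-5-(triethylsilyloxy)non-3-en-2-yl]-3,5-dimethyl-4-oxo-4H-pyran-2-yl}pentan-3-yl acetate
Conditions: 12 (1.3 equiv), 23 (1.0 equiv), NiCl2·DME (10 mol %), (3aR,3a′R,8aS,8a′S)-2,2′-(cyclopropane-1,1-diyl)bis(3a,8a-dihydro-8H-indeno[1,2-d]oxazole) (11 mol %), Mn powder (3 equiv), NaI (0.5 equiv), DMA, 0 °C → rt, 24 h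
Reagents that add atoms: none
Why: Proposed new method: enantioconvergent nickel-catalysed reductive cross-electrophile coupling of a secondary benzylic-type chloride with an alkenyl bromide (closest known type: nickel/bis(oxazoline)/manganese coupling of 1-arylethyl chlorides with (E)-alkenyl bromides), in which zerovalent nickel inserts into the C–Br bond with retention of the E geometry, the planar pyranone-stabilised radical from either epimer of 12 is captured by the chiral alkenyl–nickel species and reductive elimination sets the new doubly activated C–H stereocentre as (S) under neutral base-free conditions that tolerate the free hydroxyl, the esters and both pyranones.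

Step 14
Reactants: 24 (2S,3S)-2-{6-[(2S,3E,5R,6R,7R,8R)-8-(6-ethyl-3,5-dimethyl-4-oxo-4H-pyran-2-yl)-7-hydroxy-4,6-dimethyl-5-(triethylsilyloxy)non-3-en-2-yl]-3,5-dimethyl-4-oxo-4H-pyran-2-yl}pentan-3-yl acetate
Product: 25 (2S,3S)-2-{6-[(2S,3E,5R,6R,7R,8R)-8-(6-ethyl-3,5-dimethyl-4-oxo-4H-pyran-2-yl)-5,7-dihydroxy-4,6-dimethylnon-3-en-2-yl]-3,5-dimethyl-4-oxo-4H-pyran-2-yl}pentan-3-yl acetate
Conditions: HF·pyridine, pyridine, THF, 0 °C → rt
Reagents that add atoms: none
Why: Fluoride desilylation with buffered HF·pyridine cleaves the triethylsilyl ether without touching the acetate or the base-sensitive C–H centre made in step 13.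

Step 15
Reactants: 25 (2S,3S)-2-{6-[(2S,3E,5R,6R,7R,8R)-8-(6-ethyl-3,5-dimethyl-4-oxo-4H-pyran-2-yl)-5,7-dihydroxy-4,6-dimethylnon-3-en-2-yl]-3,5-dimethyl-4-oxo-4H-pyran-2-yl}pentan-3-yl acetate; 2 propanoic anhydride
Product: 26 (2S,3S)-2-{6-[(2S,3E,5R,6R,7R,8R)-8-(6-ethyl-3,5-dimethyl-4-oxo-4H-pyran-2-yl)-4,6-dimethyl-5,7-bis(propanoyloxy)non-3-en-2-yl]-3,5-dimethyl-4-oxo-4H-pyran-2-yl}pentan-3-yl acetate (CNP0295731.1)
Conditions: (EtCO)2O (4 equiv), pyridine, DMAP (0.2 equiv), CH2Cl2, 0 °C → rt
Reagents that add atoms: none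
Why: DMAP-catalysed esterification of both secondary hydroxyls with propanoic anhydride gives the bis(propanoate) under weakly basic conditions that avoid E1cB loss of the β-acyloxy groups and epimerisation, no stereocentre being touched.

**Compound list**

1 | pentan-3-one | CCC(=O)CC | starting material
2 | propanoic anhydride | CCC(=O)OC(=O)CC | starting material
3 | 4,6-dimethylnonane-3,5,7-trione (mixture of stereoisomers and enol forms) | CCC(=O)C(C)C(=O)C(C)C(=O)CC | intermediate
4 | 2,6-diethyl-3,5-dimethyl-4H-pyran-4-one | CCc1oc(CC)c(C)c(=O)c1C | intermediate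
5 | sodium (6Z)-2-ethyl-6-ethylidene-3,5-dimethyl-6H-pyran-4-olate | C/C=C1\OC(CC)=C(C)C([O-])=C1C.[Na+] | intermediate
6 | 2-(1-chloroethyl)-6-ethyl-3,5-dimethyl-4H-pyran-4-one (racemic) | CCc1oc(C(C)Cl)c(C)c(=O)c1C | intermediate
7 | propanoyl chloride | CCC(=O)Cl | starting material
8 | 2-ethyl-3,5-dimethyl-6-[(2R)-3-oxopentan-2-yl]-4H-pyran-4-one | CCc1oc([C@@H](C)C(=O)CC)c(C)c(=O)c1C | intermediate
9 | 2-ethyl-6-[(2S,3S)-3-hydroxypentan-2-yl]-3,5-dimethyl-4H-pyran-4-one | CCc1oc([C@@H](C)[C@H](CC)O)c(C)c(=O)c1C | intermediate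
10 | dilithium (6Z)-6-ethylidene-3,5-dimethyl-2-[(2S,3S)-3-oxidopentan-2-yl]-6H-pyran-4-olate | C/C=C1\OC([C@@H](C)[C@H](CC)[O-])=C(C)C([O-])=C1C.[Li+].[Li+] | intermediate
11 | 2-(1-chloroethyl)-6-[(2S,3S)-3-hydroxypentan-2-yl]-3,5-dimethyl-4H-pyran-4-one (both epimers at the CHCl carbon) | CC(Cl)c1oc([C@@H](C)[C@H](CC)O)c(C)c(=O)c1C | intermediate
12 | (2S,3S)-2-[6-(1-chloroethyl)-3,5-dimethyl-4-oxo-4H-pyran-2-yl]pentan-3-yl acetate (both epimers at the CHCl carbon) | CC(Cl)c1oc([C@@H](C)[C@H](CC)OC(C)=O)c(C)c(=O)c1C | intermediate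
13 | 2-methylprop-2-enal (methacrolein) | CC(=C)C=O | starting material
14 | 2,3-dibromo-2-methylpropanal (racemic) | O=CC(C)(Br)CBr | intermediate
15 | (2E)-3-bromo-2-methylprop-2-enal | O=C/C(C)=C/Br | intermediate
16 | (4R)-4-benzyl-3-propanoyl-1,3-oxazolidin-2-one | CCC(=O)N1[C@H](Cc2ccccc2)COC1=O | starting material
17 | (4R)-4-benzyl-3-[(2S,3R,4E)-5-bromo-2,4-dimethyl-3-(trimethylsilyloxy)pent-4-enoyl]-1,3-oxazolidin-2-one | O=C(N1[C@H](Cc2ccccc2)COC1=O)[C@@H](C)[C@@H](O[Si](C)(C)C)/C(C)=C/Br | intermediate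
18 | (4R)-4-benzyl-3-[(2S,3R,4E)-5-bromo-3-hydroxy-2,4-dimethylpent-4-enoyl]-1,3-oxazolidin-2-one | O=C(N1[C@H](Cc2ccccc2)COC1=O)[C@@H](C)[C@@H](O)/C(C)=C/Br | intermediate
19 | (4R)-4-benzyl-3-[(2S,3R,4E)-5-bromo-2,4-dimethyl-3-(triethylsilyloxy)pent-4-enoyl]-1,3-oxazolidin-2-one | O=C(N1[C@H](Cc2ccccc2)COC1=O)[C@@H](C)[C@@H](O[Si](CC)(CC)CC)/C(C)=C/Br | intermediate
20 | (2R,3R,4E)-5-bromo-2,4-dimethyl-3-(triethylsilyloxy)pent-4-en-1-ol | OC[C@@H](C)[C@@H](O[Si](CC)(CC)CC)/C(C)=C/Br | intermediate
21 | (2S,3R,4E)-5-bromo-2,4-dimethyl-3-(triethylsilyloxy)pent-4-enal | O=C[C@@H](C)[C@@H](O[Si](CC)(CC)CC)/C(C)=C/Br | intermediate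
22 | lithium (6Z)-2-ethyl-6-ethylidene-3,5-dimethyl-6H-pyran-4-olate | C/C=C1\OC(CC)=C(C)C([O-])=C1C.[Li+] | intermediate
23 | 2-[(2R,3R,4R,5R,6E)-7-bromo-3-hydroxy-4,6-dimethyl-5-(triethylsilyloxy)hept-6-en-2-yl]-6-ethyl-3,5-dimethyl-4H-pyran-4-one | O[C@H]([C@@H](C)[C@@H](O[Si](CC)(CC)CC)/C(C)=C/Br)[C@@H](C)c1oc(CC)c(C)c(=O)c1C | intermediate
24 | (2S,3S)-2-{6-[(2S,3E,5R,6R,7R,8R)-8-(6-ethyl-3,5-dimethyl-4-oxo-4H-pyran-2-yl)-7-hydroxy-4,6-dimethyl-5-(triethylsilyloxy)non-3-en-2-yl]-3,5-dimethyl-4-oxo-4H-pyran-2-yl}pentan-3-yl acetate | O[C@H]([C@@H](C)[C@@H](O[Si](CC)(CC)CC)/C(C)=C/[C@H](C)c1oc([C@@H](C)[C@H](CC)OC(C)=O)c(C)c(=O)c1C)[C@@H](C)c1oc(CC)c(C)c(=O)c1C | intermediate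
25 | (2S,3S)-2-{6-[(2S,3E,5R,6R,7R,8R)-8-(6-ethyl-3,5-dimethyl-4-oxo-4H-pyran-2-yl)-5,7-dihydroxy-4,6-dimethylnon-3-en-2-yl]-3,5-dimethyl-4-oxo-4H-pyran-2-yl}pentan-3-yl acetate | O[C@H]([C@@H](C)[C@@H](O)/C(C)=C/[C@H](C)c1oc([C@@H](C)[C@H](CC)OC(C)=O)c(C)c(=O)c1C)[C@@H](C)c1oc(CC)c(C)c(=O)c1C | intermediate
26 | (2S,3S)-2-{6-[(2S,3E,5R,6R,7R,8R)-8-(6-ethyl-3,5-dimethyl-4-oxo-4H-pyran-2-yl)-4,6-dimethyl-5,7-bis(propanoyloxy)non-3-en-2-yl]-3,5-dimethyl-4-oxo-4H-pyran-2-yl}pentan-3-yl acetate | CCC(=O)O[C@H]([C@@H](C)[C@@H](OC(=O)CC)/C(C)=C/[C@H](C)c1oc([C@@H](C)[C@H](CC)OC(C)=O)c(C)c(=O)c1C)[C@@H](C)c1oc(CC)c(C)c(=O)c1C | target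

**Step count and risk**

Total steps: 15. Longest linear sequence: 9 steps (13 → 26 through steps 7 to 15; the branch 1 → 12 → 26 through steps 1 to 6 and 13 to 15 is also 9).

The three steps most likely to fail:

Step 13 (the key union). The alkenyl bromide is trisubstituted, both partners are full fragments, and the pyranonyl-ethyl chloride is outside the known scope, so conversion and catalyst control at the new centre are both uncertain. The fallback sets out from 9 (and uses 23) and comes back at 24, making the same bond by closed-shell enolate alkenylation instead of radical cross-electrophile coupling. 9 is acetylated (Ac2O, pyridine, DMAP, CH2Cl2, 0 °C) to (2S,3S)-2-(6-ethyl-3,5-dimethyl-4-oxo-4H-pyran-2-yl)pentan-3-yl acetate F1. Soft enolisation of F1 (t-BuMe2SiOTf, Et3N, CH2Cl2, −78 °C; the silyloxypyrylium ion loses a proton from the unhindered ethyl CH2) gives the silyl dienol ether (2S,3S)-2-[(6Z)-4-(tert-butyldimethylsilyloxy)-6-ethylidene-3,5-dimethyl-6H-pyran-2-yl]pentan-3-yl acetate F2. F2 and 23 are then joined by a palladium-catalysed enantioselective γ-alkenylation of the silyl dienol ether (Pd(dba)2, a chiral biaryl monophosphine, ZnF2, DMF, rt), which gives 24 under non-basic conditions so the tertiary centre is not scrambled.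

Step 3 (asymmetric reductive acylation). The ketone 8 carries a C–H that is both lateral to the pyranone and α to a ketone, so it may form in low enantiomeric excess or epimerise before step 4. The fallback sets out from 4 and comes back at 9, replacing catalyst control by an aldol and a resolution. 4 is deprotonated (LiN(SiMe3)2, THF, −78 °C) to lithium dienolate 22, which is added to propanal to give the racemic anti aldol (2S,3S)/(2R,3R)-2-ethyl-6-(3-hydroxypentan-2-yl)-3,5-dimethyl-4H-pyran-4-one F3. Lipase-catalysed kinetic resolution (immobilised Candida antarctica lipase B, vinyl acetate, MTBE, 30 °C) acetylates the (3R) alcohol, as the Kazlauskas rule predicts, to (2R,3R)-2-(6-ethyl-3,5-dimethyl-4-oxo-4H-pyran-2-yl)pentan-3-yl acetate F4, which is removed by chromatography and leaves 9 (at most half of the material).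

Step 12 (vinylogous aldol). The Felkin/1,3-anti sense at the carbinol is well founded, but the simple anti selectivity at the pyranone-bearing carbon comes from an open transition state and may be modest. The fallback sets out from 4 (and uses 21) and comes back at 23, generating the nucleophile from a halide under non-basic conditions. 4 is brominated at the lateral position as in step 2 (NaN(SiMe3)2, THF, −78 °C, through sodium dienolate 5; then BrCCl2CCl2Br) to racemic 2-(1-bromoethyl)-6-ethyl-3,5-dimethyl-4H-pyran-4-one F5. F5 is added to 21 with CrCl2 (3 equiv) and LiI (cat.) in THF at rt: the chromium dienolate (Nozaki–Hiyama/Reformatsky type) reacts through a compact closed transition state that is expected to be anti- and Felkin-selective, giving 23.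

Further compounds
F1 | step 13 | (2S,3S)-2-(6-ethyl-3,5-dimethyl-4-oxo-4H-pyran-2-yl)pentan-3-yl acetate | CCc1oc([C@@H](C)[C@H](CC)OC(C)=O)c(C)c(=O)c1C
F2 | step 13 | (2S,3S)-2-[(6Z)-4-(tert-butyldimethylsilyloxy)-6-ethylidene-3,5-dimethyl-6H-pyran-2-yl]pentan-3-yl acetate | C/C=C1\OC([C@@H](C)[C@H](CC)OC(C)=O)=C(C)C(O[Si](C)(C)C(C)(C)C)=C1C
F3 | step 3 | racemic anti aldol, (2S,3S)/(2R,3R)-2-ethyl-6-(3-hydroxypentan-2-yl)-3,5-dimethyl-4H-pyran-4-one | CCc1oc([C@@H](C)[C@H](CC)O)c(C)c(=O)c1C.CCc1oc([C@H](C)[C@@H](CC)O)c(C)c(=O)c1C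
F4 | step 3 | (2R,3R)-2-(6-ethyl-3,5-dimethyl-4-oxo-4H-pyran-2-yl)pentan-3-yl acetate | CCc1oc([C@H](C)[C@@H](CC)OC(C)=O)c(C)c(=O)c1C
F5 | step 12 | 2-(1-bromoethyl)-6-ethyl-3,5-dimethyl-4H-pyran-4-one (racemic) | CCc1oc(C(C)Br)c(C)c(=O)c1C
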